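In this stirred vessel the reagent starts in the second phase, while in the first phase substrate turns into target and target into over-reacted product.

| flask | substrate | reagent in the second phase | remark | time | volume of the second phase over the first |
|---|---|---|---|---|---|
| dawn | 0.13 M | 0.30 M | run made earlier |  |  |
| Friday's | 0.030 M | 0.300 M |  | 4.0 h | 1.0 |
| Wednesday's | 0.080 M | 0.100 M |  | 4.0 h | 1.0 |
| Monday's | 0.12 M | 0.300 M |  | 4.0 h | 1.0 |
| Sunday's | 0.12 M | 0.600 M |  | 4.0 h | 1.0 |

dawn run (percent of the substrate charged)

| time / h | target / % | over-reacted product / % |
|---|---|---|
| 0.167 | 1.4 | 0 |
| 0.500 | 7.0 | 1.1 |
| 0.833 | 13.7 | 2.5 |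
| 1.33 | 21.4 | 4.8 |
| 2.00 | 29.6 | 11.8 |
| 2.50 | 30.8 | 15.4 |

(scatter of a reading: 0.5 percentage points)

- in the second phase: reagent in the second phase; everything else is in the first
- charges count per volume of the first phase; a concentration in a rate is the amount of a species over the volume of its own phase; every rate counts per litre of the first phase
- what was read earlier has a scatter of 0.5 percentage points, one standard deviation
- the earlier runs hold the two phases in the same ratio of volumes as the flask asked about

* the flasks put in order of share of target in all that became target or over-reacted product, best first, at 4.0 h (Friday's / Wednesday's / Monday's / Sunday's)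
* the share of target in all that became target or over-reacted product of the flask you put first, at 4.0 h
* the share of target in all that became target or over-reacted product of the flask you put last, at 4.0 h

What sets the share of target? I assume that substrate and target each react first order with the same reagent, so the reagent cancels from the split. Let x be the fraction of substrate left, c the fraction converted, and P and Q the target and over-reacted product as fractions of the substrate charged. Per unit of substrate used, Q then grows as s·P/x, where s, the selectivity factor, is the rate constant of over-reaction over that of the first step. Replacing the climbing P/x by the mean of its two end values gives Q/P = s·c/(2x). The last dawn reading gives 1.16 for s, that ratio of rate constants.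

How far does each flask get? Up to its last reading, the dawn run has a mean pace ln(1/x)/t of 0.248 h⁻¹. Scaled by the reagent charge, ln(1/x) at 4.0 h is 0.331 for Wednesday's, 0.992 for Monday's and 1.98 for Sunday's. My shares, in that order, are therefore 81.5 %, 50.4 % and 21.6 %.

Where does Friday's go? Friday's flask has Monday's reagent but a quarter of its substrate, so it should draw less reagent and run further. I place it behind Monday's and ahead of Sunday's, which has twice the reagent.

The forecast says Wednesday's > Monday's > Friday's > Sunday's, with 80 % (75 % to 85 %) first and 25 % (17 % to 32 %) last. One of its grounds is “The share of target therefore depends only on conversion”, and it puts over-reaction at about 1.3 times as fast as the first step, against my 1.16.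

The flasks give Wednesday's > Monday's > Friday's > Sunday's: 78.7 %, 52.3 %, 37.6 % and 22.7 %.

    reagent in the reaction phase ⇌ reagent in the second phase, rate k1*([reagent in the reaction phase] - [reagent in the second phase]/K1) per volume of the first phase (partition coefficient = 1.10, kL = 0.00740 min⁻¹)
    substrate + reagent in the reaction phase → target (k = 0.110 L mol⁻¹ min⁻¹)
    reagent in the reaction phase + target → over-reacted product (k = 0.140 L mol⁻¹ min⁻¹)
    reagent in the reaction phase → decomposed reagent (k = 0.00820 min⁻¹)

Wednesday's keeps 69.2 % of its substrate at 4.00 h, and s turns that into 79.5 %, against the flask's 78.7 %. For the same flask read at 10 h, the mean pace reckons 43.8 % of the substrate left. That flask holds 55.6 %, with reagent in the second phase down to 6.98 % of its charge. From that substrate s gives 68.3 %, and the flask gives 67.9 %.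

Readings and results were generated by integration with constants of no real substance.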